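## Retrosynthetic overview

1. Target 23 comes from bis-silyl ether 22 by desilylation. The C5 hydroxypropenyl chain of 22 is attached to 19 by sterically directed C–H borylation and Suzuki coupling with iodoallyl alcohol 20.
2. Compound 19 comes from phenol 18 by O-methylation of the 7-hydroxyl that the ring-forming step delivers.
3. Key disconnection: 18 comes from ethynyl ether 16 by gold-catalysed furan–yne cycloisomerisation. The furan is consumed, and benzene ring A and the dihydrofuran ring are created together.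
4. Compound 16 comes from alcohol 11 and trichloroethylene 12. Alcohol 11 comes from an Evans syn-aldol of furylacetyl imide 6 (from 3 and 4) with silylated syringaldehyde 2, which fixes C2 and C3 before any new ring exists.
5. Ring order: the syringyl ring is bought; ring A and the dihydrofuran ring form simultaneously in step 7.

Assumption: the SMILES is read as the (2R,3S)-trans isomer, and 3, 4 and 20 are taken as catalogue reagents.

## Route

Step 1
Reactants: 1 syringaldehyde
Product: 2 3,5-dimethoxy-4-(triisopropylsilyloxy)benzaldehyde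
Conditions: TIPSCl, imidazole, DMAP (cat.), DMF, 40 °C
Reagents that add atoms: triisopropylsilyl chloride, CC(C)[Si](Cl)(C(C)C)C(C)C
Why: O-silylation of the hindered phenol; the bulky aryl silyl ether is chosen to survive KH, n-BuLi and K2CO3 later and to fall off with fluoride at the end.

Step 2
Reactants: 3 2-(furan-2-yl)acetic acid; 4 (R)-4-benzyloxazolidin-2-one
Product: 6 (R)-4-benzyl-3-[2-(furan-2-yl)acetyl]oxazolidin-2-one, via mixed pivalic anhydride 5 (not isolated)
Conditions: PivCl, Et3N, THF, −20 °C; then 4, LiCl, rt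
Reagents that add atoms: none
Why: N-acylation of the Evans auxiliary through the mixed anhydride, the standard mild method for arylacetic acids.

Step 3
Reactants: 6 (R)-4-benzyl-3-[2-(furan-2-yl)acetyl]oxazolidin-2-one; 2 3,5-dimethoxy-4-(triisopropylsilyloxy)benzaldehyde
Product: 9 (R)-4-benzyl-3-[(2S,3R)-3-[3,5-dimethoxy-4-(triisopropylsilyloxy)phenyl]-2-(furan-2-yl)-3-hydroxypropanoyl]oxazolidin-2-one, via boron enolate 7 (not isolated), via boron aldolate 8 (not isolated)
Conditions: Bu2BOTf, iPr2NEt, CH2Cl2, −78 to 0 °C; then 2, −78 to 0 °C; pH 7 buffer, MeOH, H2O2, 0 °C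
Reagents that add atoms: none
Why: Evans syn-aldol; the Z-boron enolate reacts through a closed Zimmerman–Traxler transition state on the face away from the benzyl group of the (R)-auxiliary, setting both stereocentres as the (2S,3R) syn pair, which maps onto trans-(2R,3S) in the final ring.

Step 4
Reactants: 9 aldol adduct
Product: 10 (1R,2S)-1-[3,5-dimethoxy-4-(triisopropylsilyloxy)phenyl]-2-(furan-2-yl)propane-1,3-diol
Conditions: LiBH4, MeOH (1 equiv), THF, 0 °C
Reagents that add atoms: none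
Why: reductive cleavage of the imide by borohydride gives the primary alcohol and returns the auxiliary without touching either stereocentre.

Step 5
Reactants: 10 diol
Product: 11 (1R,2S)-1-[3,5-dimethoxy-4-(triisopropylsilyloxy)phenyl]-2-(furan-2-yl)-3-(triisopropylsilyloxy)propan-1-ol
Conditions: TIPSCl (1.1 equiv), imidazole, DMF, 0 °C to rt
Reagents that add atoms: triisopropylsilyl chloride, CC(C)[Si](Cl)(C(C)C)C(C)C
Why: selective silylation of the primary hydroxyl over the hindered secondary benzylic one; the triisopropylsilyl group is chosen because it does not migrate to the neighbouring alkoxide under KH.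

Step 6
Reactants: 11 secondary alcohol; 12 trichloroethylene
Product: 16 (1R,2S)-1-[3,5-dimethoxy-4-(triisopropylsilyloxy)phenyl]-1-(ethynyloxy)-2-(furan-2-yl)-3-(triisopropylsilyloxy)propane, via dichlorovinyl ether 13 (not isolated), via chloroethynyl ether 14 (not isolated), via lithium alkynyl ether 15 (not isolated)
Conditions: KH (2 equiv), THF, 0 °C; 12, −50 °C to rt; then n-BuLi (2.4 equiv), −78 to −40 °C; MeOH, −78 °C; kept cold, used crude
Reagents that add atoms: none
Why: Greene ynol ether synthesis; the potassium alkoxide adds to dichloroacetylene generated in the flask, and n-BuLi then eliminates HCl and exchanges the remaining chlorine, with no bond to either stereocentre made or broken.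

Step 7
Reactants: 16 ethynyl ether
Product: 18 (2R,3S)-2-[3,5-dimethoxy-4-(triisopropylsilyloxy)phenyl]-3-[(triisopropylsilyloxy)methyl]-2,3-dihydro-1-benzofuran-7-ol, via arene oxide 17 (not isolated)
Conditions: (Ph3P)AuNTf2 (3 mol%), 4 Å MS, CH2Cl2, −20 °C to rt
Reagents that add atoms: none
Why: Hashmi furan–yne phenol synthesis; monovalent gold activates the ynol ether, the tethered furan attacks it, and the resulting cyclopropyl gold carbene opens and recloses through arene oxide 17. The ring oxygen directs opening of 17 so that the hydroxyl lands on the former alkyne terminus (C7). Ring A and the dihydrofuran ring form in one operation, and the aldol stereocentres are carried over unchanged as trans-(2R,3S).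

Step 8
Reactants: 18 phenol
Product: 19 (2R,3S)-2-[3,5-dimethoxy-4-(triisopropylsilyloxy)phenyl]-7-methoxy-3-[(triisopropylsilyloxy)methyl]-2,3-dihydro-1-benzofuran
Conditions: MeI, K2CO3, acetone, rt
Reagents that add atoms: iodomethane, CI
Why: Williamson ether synthesis on the only free phenol; the hindered aryl silyl ether is stable to anhydrous carbonate at room temperature.

Step 9
Reactants: 19 methyl ether; 20 (E)-3-iodoprop-2-en-1-ol
Product: 22 (E)-3-[(2R,3S)-2-[3,5-dimethoxy-4-(triisopropylsilyloxy)phenyl]-7-methoxy-3-[(triisopropylsilyloxy)methyl]-2,3-dihydro-1-benzofuran-5-yl]prop-2-en-1-ol, via aryl pinacol boronate 21 (not isolated)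
Conditions: [Ir(OMe)(cod)]2 (1.5 mol%), dtbpy (3 mol%), B2pin2, THF, 80 °C; evaporate; then 20, Pd(dppf)Cl2 (5 mol%), K3PO4 aq, THF, 40 °C
Reagents that add atoms: none
Why: sterically controlled iridium-catalysed C–H borylation followed by Suzuki–Miyaura coupling; C5–H is the only aromatic C–H in 19 with no ortho substituent, and the alkenyl iodide couples with retention of its E geometry.

Step 10
Reactants: 22 bis-silyl ether
Product: 23 4-[(2R,3S)-3-(hydroxymethyl)-5-[(E)-3-hydroxyprop-1-enyl]-7-methoxy-2,3-dihydro-1-benzofuran-2-yl]-2,6-dimethoxyphenol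
Conditions: TBAF, AcOH (1:1), THF, 0 °C to rt
Reagents that add atoms: none
Why: fluoride desilylation removes both triisopropylsilyl groups; the acetic acid buffer keeps the liberated syringyl phenol from opening the benzylic ether through a quinone methide.

## Compound list

1 | syringaldehyde (4-hydroxy-3,5-dimethoxybenzaldehyde) | COc1cc(C=O)cc(OC)c1O | starting material
2 | 3,5-dimethoxy-4-(triisopropylsilyloxy)benzaldehyde | COc1cc(C=O)cc(OC)c1O[Si](C(C)C)(C(C)C)C(C)C | intermediate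
3 | 2-(furan-2-yl)acetic acid | OC(=O)Cc1ccco1 | starting material
4 | (R)-4-benzyloxazolidin-2-one | O=C1OC[C@@H](Cc2ccccc2)N1 | starting material
5 | 2-(furan-2-yl)acetic pivalic anhydride | CC(C)(C)C(=O)OC(=O)Cc1ccco1 | intermediate
6 | (R)-4-benzyl-3-[2-(furan-2-yl)acetyl]oxazolidin-2-one | O=C1OC[C@@H](Cc2ccccc2)N1C(=O)Cc1ccco1 | intermediate
7 | (Z)-dibutylboron enolate of 6 | CCCCB(CCCC)O/C(=C\c1ccco1)N1C(=O)OC[C@H]1Cc1ccccc1 | intermediate
8 | dibutylboron aldolate of 9 | COc1cc([C@H](OB(CCCC)CCCC)[C@H](C(=O)N2C(=O)OC[C@H]2Cc2ccccc2)c2ccco2)cc(OC)c1O[Si](C(C)C)(C(C)C)C(C)C | intermediate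
9 | (R)-4-benzyl-3-[(2S,3R)-3-[3,5-dimethoxy-4-(triisopropylsilyloxy)phenyl]-2-(furan-2-yl)-3-hydroxypropanoyl]oxazolidin-2-one | COc1cc([C@H](O)[C@H](C(=O)N2C(=O)OC[C@H]2Cc2ccccc2)c2ccco2)cc(OC)c1O[Si](C(C)C)(C(C)C)C(C)C | intermediate
10 | (1R,2S)-1-[3,5-dimethoxy-4-(triisopropylsilyloxy)phenyl]-2-(furan-2-yl)propane-1,3-diol | COc1cc([C@H](O)[C@H](CO)c2ccco2)cc(OC)c1O[Si](C(C)C)(C(C)C)C(C)C | intermediate
11 | (1R,2S)-1-[3,5-dimethoxy-4-(triisopropylsilyloxy)phenyl]-2-(furan-2-yl)-3-(triisopropylsilyloxy)propan-1-ol | COc1cc([C@H](O)[C@H](CO[Si](C(C)C)(C(C)C)C(C)C)c2ccco2)cc(OC)c1O[Si](C(C)C)(C(C)C)C(C)C | intermediate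
12 | trichloroethylene | ClC=C(Cl)Cl | starting material
13 | (E)-1,2-dichlorovinyl ether of 11 | COc1cc([C@H](O/C(Cl)=C\Cl)[C@H](CO[Si](C(C)C)(C(C)C)C(C)C)c2ccco2)cc(OC)c1O[Si](C(C)C)(C(C)C)C(C)C | intermediate
14 | chloroethynyl ether of 11 | COc1cc([C@H](OC#CCl)[C@H](CO[Si](C(C)C)(C(C)C)C(C)C)c2ccco2)cc(OC)c1O[Si](C(C)C)(C(C)C)C(C)C | intermediate
15 | lithium alkynyl ether (lithium acetylide of 16) | COc1cc([C@H](OC#C[Li])[C@H](CO[Si](C(C)C)(C(C)C)C(C)C)c2ccco2)cc(OC)c1O[Si](C(C)C)(C(C)C)C(C)C | intermediate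
16 | (1R,2S)-1-[3,5-dimethoxy-4-(triisopropylsilyloxy)phenyl]-1-(ethynyloxy)-2-(furan-2-yl)-3-(triisopropylsilyloxy)propane | COc1cc([C@H](OC#C)[C@H](CO[Si](C(C)C)(C(C)C)C(C)C)c2ccco2)cc(OC)c1O[Si](C(C)C)(C(C)C)C(C)C | intermediate
17 | arene oxide: 6,7-epoxide of the (2R,3S)-2-aryl-3-(silyloxymethyl)-2,3,6,7-tetrahydro-1-benzofuran, epoxide configuration undefined | COc1cc([C@@H]2OC3=C(C=CC4OC34)[C@H]2CO[Si](C(C)C)(C(C)C)C(C)C)cc(OC)c1O[Si](C(C)C)(C(C)C)C(C)C | intermediate
18 | (2R,3S)-2-[3,5-dimethoxy-4-(triisopropylsilyloxy)phenyl]-3-[(triisopropylsilyloxy)methyl]-2,3-dihydro-1-benzofuran-7-ol | COc1cc([C@@H]2Oc3c(O)cccc3[C@H]2CO[Si](C(C)C)(C(C)C)C(C)C)cc(OC)c1O[Si](C(C)C)(C(C)C)C(C)C | intermediate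
19 | (2R,3S)-2-[3,5-dimethoxy-4-(triisopropylsilyloxy)phenyl]-7-methoxy-3-[(triisopropylsilyloxy)methyl]-2,3-dihydro-1-benzofuran | COc1cc([C@@H]2Oc3c(OC)cccc3[C@H]2CO[Si](C(C)C)(C(C)C)C(C)C)cc(OC)c1O[Si](C(C)C)(C(C)C)C(C)C | intermediate
20 | (E)-3-iodoprop-2-en-1-ol | OC/C=C/I | starting material
21 | 5-(pinacolboryl) derivative of 19 | COc1cc([C@@H]2Oc3c(OC)cc(B4OC(C)(C)C(C)(C)O4)cc3[C@H]2CO[Si](C(C)C)(C(C)C)C(C)C)cc(OC)c1O[Si](C(C)C)(C(C)C)C(C)C | intermediate
22 | (E)-3-[(2R,3S)-2-[3,5-dimethoxy-4-(triisopropylsilyloxy)phenyl]-7-methoxy-3-[(triisopropylsilyloxy)methyl]-2,3-dihydro-1-benzofuran-5-yl]prop-2-en-1-ol | COc1cc([C@@H]2Oc3c(OC)cc(/C=C/CO)cc3[C@H]2CO[Si](C(C)C)(C(C)C)C(C)C)cc(OC)c1O[Si](C(C)C)(C(C)C)C(C)C | intermediate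
23 | 4-[(2R,3S)-3-(hydroxymethyl)-5-[(E)-3-hydroxyprop-1-enyl]-7-methoxy-2,3-dihydro-1-benzofuran-2-yl]-2,6-dimethoxyphenol | COc1cc([C@@H]2Oc3c(OC)cc(/C=C/CO)cc3[C@H]2CO)cc(OC)c1O | target

## Step count and risks

Total steps: 10. Longest linear sequence: 9 (steps 2 to 10 from 3, or step 1 and steps 3 to 10 from 1).

**Step 7 (most likely to fail).** The gold-activated ynol ether sits on an electron-rich benzylic carbon and may ionise or shift its benzyl group instead of being attacked by the furan. The furan also lacks a 5-substituent, which usually slows this reaction, and traces of water hydrate the ynol ether. The fallback buys ring A instead of building it. It sets out from 2 and comes back at 19.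
- 2-(2-Bromo-3-methoxyphenyl)acetic acid F3 is coupled to 4 (PivCl, Et3N, LiCl) to give (R)-4-benzyl-3-[2-(2-bromo-3-methoxyphenyl)acetyl]oxazolidin-2-one F4.
- The same Evans syn-aldol with 2 gives the (2R,3R) adduct F5.
- LiBH4 gives the (1R,2S) diol F6, and TIPSCl gives the primary silyl ether F7.
- Intramolecular Ullmann-type O-arylation (CuI, 1,10-phenanthroline, K3PO4, toluene, 110 °C) closes the dihydrofuran with retention at both centres and delivers 19 directly.

**Step 6.** The potassium alkoxide of 11 may fragment or shuffle silyl groups, and the benzylic ynol ether is thermally labile. The fallback avoids the alkoxide. It sets out from 11 and comes back at 16.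
- Alcohol 11 is formylated (acetic formic anhydride, pyridine) to the formate ester F1.
- Dibromo-olefination (CBr4, PPh3, CH2Cl2) gives the 2,2-dibromovinyl ether F2.
- n-BuLi at −78 °C followed by MeOH converts F2 through lithium alkynyl ether 15 into 16.

**Step 9.** Borylation could give some C6 isomer, and the free iodoallyl alcohol can degrade under palladium and base. The fallback builds the side chain by metathesis. It sets out from 19 and comes back at 22.
- Boronate 21 is isolated and purified by chromatography.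
- Suzuki coupling with vinyl bromide (Pd(dppf)Cl2, K3PO4) gives the 5-vinyl compound F8.
- Cross-metathesis of F8 with (Z)-but-2-ene-1,4-diol using the second-generation Hoveyda–Grubbs catalyst in CH2Cl2 at 40 °C gives the E-allylic alcohol 22.

Further compounds
F1 | step 6 | formate ester of 11, (1R,2S)-1-[3,5-dimethoxy-4-(triisopropylsilyloxy)phenyl]-2-(furan-2-yl)-3-(triisopropylsilyloxy)propyl formate | COc1cc([C@H](OC=O)[C@H](CO[Si](C(C)C)(C(C)C)C(C)C)c2ccco2)cc(OC)c1O[Si](C(C)C)(C(C)C)C(C)C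
F2 | step 6 | 2,2-dibromovinyl ether of 11 | COc1cc([C@H](OC=C(Br)Br)[C@H](CO[Si](C(C)C)(C(C)C)C(C)C)c2ccco2)cc(OC)c1O[Si](C(C)C)(C(C)C)C(C)C
F3 | step 7 | 2-(2-bromo-3-methoxyphenyl)acetic acid | COc1cccc(CC(O)=O)c1Br
F4 | step 7 | (R)-4-benzyl-3-[2-(2-bromo-3-methoxyphenyl)acetyl]oxazolidin-2-one | COc1cccc(CC(=O)N2C(=O)OC[C@H]2Cc2ccccc2)c1Br
F5 | step 7 | (R)-4-benzyl-3-[(2R,3R)-2-(2-bromo-3-methoxyphenyl)-3-[3,5-dimethoxy-4-(triisopropylsilyloxy)phenyl]-3-hydroxypropanoyl]oxazolidin-2-one | COc1cc([C@H](O)[C@H](C(=O)N2C(=O)OC[C@H]2Cc2ccccc2)c2cccc(OC)c2Br)cc(OC)c1O[Si](C(C)C)(C(C)C)C(C)C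
F6 | step 7 | (1R,2S)-2-(2-bromo-3-methoxyphenyl)-1-[3,5-dimethoxy-4-(triisopropylsilyloxy)phenyl]propane-1,3-diol | COc1cc([C@H](O)[C@H](CO)c2cccc(OC)c2Br)cc(OC)c1O[Si](C(C)C)(C(C)C)C(C)C
F7 | step 7 | (1R,2S)-2-(2-bromo-3-methoxyphenyl)-1-[3,5-dimethoxy-4-(triisopropylsilyloxy)phenyl]-3-(triisopropylsilyloxy)propan-1-ol | COc1cc([C@H](O)[C@H](CO[Si](C(C)C)(C(C)C)C(C)C)c2cccc(OC)c2Br)cc(OC)c1O[Si](C(C)C)(C(C)C)C(C)C
F8 | step 9 | (2R,3S)-2-[3,5-dimethoxy-4-(triisopropylsilyloxy)phenyl]-7-methoxy-3-[(triisopropylsilyloxy)methyl]-5-vinyl-2,3-dihydro-1-benzofuran | COc1cc([C@@H]2Oc3c(OC)cc(C=C)cc3[C@H]2CO[Si](C(C)C)(C(C)C)C(C)C)cc(OC)c1O[Si](C(C)C)(C(C)C)C(C)C
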